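## The problem

The target 21 is an isoflavan quinone in which a chroman (ring A fused to the pyran ring C) bearing 6-OH, 7-OMe and 8-OMe is joined through C3 to C1′ of a 2,3-dimethoxy-1,4-benzoquinone (ring B). C3 is the only stereocenter and is (S), so nothing in the molecule can relay to it and its configuration must come from a reagent or an auxiliary; it is a methine bound to three carbons (C2, C4 and C1′) with no heteroatom on it to direct a reaction. The quinone tolerates neither organometallics, bases nor reductants, and the C3 hydrogen sits next to the quinone double bond, where base could shift the double bond and erase the stereocenter. Ring B therefore has to travel as a protected hydroquinone and be oxidised last under neutral conditions, beside the electron-rich ring A phenol. Closing ring C through O1–C2 raises a selectivity problem, because the ortho oxygen of ring B could attack C2 equally well and give a five-membered dihydrobenzofuran, so the two rings need different protecting groups. Both rings share one pattern, a 1,4-dioxygenated 2,3-dimethoxybenzene substituted next to one oxygen, and can both come from quinone 2. The feature that enables the key step is that C3 bears one hydrogen and three carbons: it can be supplied as the CH unit of dichloromethane 12, inserted between a ring A benzyl group on boron (C4) and a ring B aryl nucleophile (C1′), with boron left on C3 as the handle for C2.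

## Retrosynthesis

**21 from 19.** No skeletal bond is cut. The quinone is traced to the hydroquinone bis(benzyl) ether 19 through the free hydroquinone 20. Oxidative demethylation of a tetramethoxyarene was set aside because it could not tell ring B from the equally electron-rich ring A. Benzyl ethers leave by neutral hydrogenolysis, and 20 is then oxidised by the mildest class of oxidant. The forward step must oxidise ring B only and stay free of base.

**19 from 17 (O1–C2).** Cutting the alkyl–oxygen bond of ring C is preferred to the aryl–oxygen bond C8a–O1, which would need a ring A halide and metal catalysis. It opens the chroman to a 2,3-diarylpropyl chain whose only stereocenter is C3. The forward reaction is an intramolecular Williamson closure of hydroquinone mesylate 18, made from mesylate 17, which comes from alcohol 16. Ring B stays benzylated so its ortho oxygen cannot compete. Both ring A oxygens can be MOM ethers and be freed together, because only the ortho one can reach C2. A sulfonate is used rather than an azodicarboxylate-based dehydration, since azodicarboxylates are known to dehydrogenate hydroquinones.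

**16 from 14 (C2–C3).** A primary alcohol next to the stereocenter maps onto a secondary boronic ester. A one-carbon carbenoid is inserted into the C3–B bond of 14 with retention (giving 15) and the new C–B bond is oxidised. Bringing C2 in with ring B as an arylacetate would need a separate source of chirality. Here C3 remains a boron-bearing carbon, which is what the key step produces. The forward step needs the carbenoid to add to a hindered boron atom.

**14 from 8, 12 and 11 (C3–C4 and C3–C1′).** Both carbon–carbon bonds to the stereocenter that involve the aromatic halves are cut at once. C3 then reduces to dichloromethane 12, ring A to benzylboronic ester 8 and ring B to Grignard reagent 11. Cutting only one of these bonds would leave an asymmetric alkylation or an asymmetric arylation to be solved separately. The double cut leaves two achiral arenes and the commercial C2-symmetric diol 5 as the sole source of chirality. The forward reaction must displace the two chlorides in a fixed order and sense and must not let the intermediate chloride 13 epimerise.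

**8 from 7, and 7 from 4 and 5.** The benzylic carbon C4 is removed by reversing a one-carbon insertion into the aryl–boron bond of 7. The boron of 7 is traced to a directed ortho-metalation of bis(MOM) ether 4, through boronic acid 6, and esterification with diol 5. This avoids benzyl halides of a very electron-rich ortho-alkoxy arene and their coupling-prone organometallics. The MOM groups serve twice, as directing groups here and as the ring A protection that falls before ring closure.

**11 from 10 and 9; 9 and 4 from 3; 3 from 2; 2 from 1.** Grignard reagent 11 comes from bromide 10, obtained by brominating bis(benzyl) ether 9. Both 9 and 4 are O-alkylation products of the same hydroquinone 3, which is prepared once by reducing quinone 2 and then divided between the two branches. Quinone 2 comes from the commercial phenol 1 by para-oxidation. One hydroquinone thus feeds both rings, and the two halves differ only in the protecting group.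

## Roads not taken

**Alternative 1:** Ring B is built last from a four-membered ring. The cut removes the quinone down to dimethyl squarate A4 and the chromanyl alkyne A3. Deprotonated A3 adds to A4 to give the 4-alkynyl-4-hydroxycyclobutenone A2. Heating opens A2 to an alkynylketene that closes to the six-membered ring and delivers the silyl-protected quinone A1.
- Merits: ring B arrives in its final oxidation state with both methoxy groups from a cheap reagent; no hydroquinone has to be protected or oxidised; the regiochemistry of the quinone is fixed by the mechanism. In the end-game this road is better than the chosen plan, which must oxidise ring B beside a free ring A phenol.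
- Weak points: the strategy does not address C3. The stereocenter must already be present in A3, a 3-ethynylchroman that needs its own asymmetric synthesis and a chroman closure beforehand. The thermal rearrangement of alkyl-substituted alkynylcyclobutenones can divert to alkylidene cyclopentenediones. A desilylation on the finished quinone is still required.
- Comparison: the chosen plan sets C3 while forming two of its bonds and needs no separate enantioselective entry to a fragment.

**Alternative 2:** The cut is C3–C1′ together with the benzylic C4–O bond of a pterocarpan. Chromene A6 and quinone 2 combine under TiCl4/Ti(OiPr)4 with a TADDOL ligand in a formal (3+2) cycloaddition to give the cis-pterocarpan A5. Hydrogenolysis of its benzylic C–O bond and benzyl ether would lead to hydroquinone 20 and then to 21.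
- Merits: this is clearly the shortest road; ring B enters with its oxygenation in place; the superfluous second stereocenter is erased by the same hydrogenolysis that removes the protecting group.
- Weak points: the enantioselectivity rests on a stoichiometric chiral TiCl4/Ti(OiPr)4–TADDOL promoter whose performance depends on the substrate. A6 is a very electron-rich, acid-sensitive styrene-type ether that can oligomerise under the Lewis acid. (2+2) adducts compete with the (3+2) adduct. There is no built-in way to raise the enantiomeric purity if the addition is only moderately selective.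
- Comparison: in step count this road is better. The chosen plan sets against it a C2-symmetric auxiliary with a predictable sense of induction, and diastereomeric boronic esters that can be purified before the auxiliary is removed.

**Alternative 3:** C3 is again a one-carbon unit, but it is inserted into a heterocycle. The cut excises C3 from ring C and leaves benzofuran A8. The carbene released from chlorodiazirine A9 cyclopropanates the furan double bond, and ring opening with loss of chloride forms C2–C3 and C3–C4 and gives the isoflavylium salt A7.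
- Merits: highly convergent, two bonds and the whole carbon skeleton in one step, from a simple benzofuran.
- Weak points: A7 is planar, so C3 is not set and a later enantioselective reduction of a hindered 2′-substituted isoflavene-type intermediate would have to do it. Chlorodiazirines of very electron-rich arenes are labile. Carbene insertion into benzofurans is less established than into indoles and pyrroles. The pyrylium salt is sensitive to nucleophiles.
- Comparison: this road forms the skeleton in fewer bond-forming steps. The chosen plan fixes the configuration in the same step that forms the bonds, rather than deferring it to a reduction of uncertain outcome.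

Key step: step 9

Assumption: the sense of induction follows the usual rule for boronic esters of C2-symmetric diols in this homologation, an (R,R)-diol giving the (αS)-chloride. The (S,S)-diol 5 should therefore give (1R)-13 and, after inversion, (1S)-14. If the opposite sense were found, the (R,R)-diol would be used with no other change.

## Route

Step 1
Reactants: 1 2,3-dimethoxyphenol
Product: 2 2,3-dimethoxy-1,4-benzoquinone
Conditions: (KSO3)2NO, KH2PO4, H2O/acetone, 0 °C → rt
Reagents that add atoms: potassium nitrosodisulfonate, [K+].[K+].[O]N(S(=O)(=O)[O-])S(=O)(=O)[O-]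
Why: Teuber oxidation: potassium nitrosodisulfonate converts a phenol with a free para position into the para-quinone, and the para carbon of 1 is open and activated by the neighbouring methoxy group.

Step 2
Reactants: 2 2,3-dimethoxy-1,4-benzoquinone
Product: 3 2,3-dimethoxybenzene-1,4-diol
Conditions: Na2S2O4, H2O/EtOAc, rt (Ar); extraction and evaporation under Ar
Reagents that add atoms: none
Why: Na2S2O4 reduction of a para-quinone to its hydroquinone is routine; 3 is isolated once under argon, stored cold and divided between the ring A and ring B branches.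

Step 3
Reactants: 3 2,3-dimethoxybenzene-1,4-diol
Product: 4 2,3-dimethoxy-1,4-bis(methoxymethoxy)benzene
Conditions: MOMCl, i-Pr2NEt, CH2Cl2, 0 °C → rt (Ar)
Reagents that add atoms: chloromethyl methyl ether (MOMCl), COCCl
Why: O-Alkylation of both phenols with MOMCl and a hindered amine base is a standard acetal protection; working under argon keeps the air-sensitive hydroquinone from reoxidising before both oxygens are capped.

Step 4
Reactants: 4 2,3-dimethoxy-1,4-bis(methoxymethoxy)benzene; 5 (1S,2S)-1,2-dicyclohexylethane-1,2-diol
Product: 7 (4S,5S)-4,5-dicyclohexyl-2-[3,4-dimethoxy-2,5-bis(methoxymethoxy)phenyl]-1,3,2-dioxaborolane, via arylboronic acid 6 (not isolated)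
Conditions: n-BuLi, TMEDA, THF, 0 °C; B(Oi-Pr)3, −78 °C → rt; 1 M HCl to pH 6; then 5, MgSO4, Et2O, rt
Reagents that add atoms: triisopropyl borate, CC(C)OB(OC(C)C)OC(C)C
Why: Directed ortho-metalation: the MOM ether directs n-BuLi to the ring C–H next to it (the two free positions are equivalent), the aryllithium is borylated, and the crude boronic acid 6 is esterified with diol 5 under dehydrating conditions.

Step 5
Reactants: 7 (4S,5S)-4,5-dicyclohexyl-2-[3,4-dimethoxy-2,5-bis(methoxymethoxy)phenyl]-1,3,2-dioxaborolane
Product: 8 (4S,5S)-4,5-dicyclohexyl-2-{[3,4-dimethoxy-2,5-bis(methoxymethoxy)phenyl]methyl}-1,3,2-dioxaborolane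
Conditions: BrCH2Cl, n-BuLi, THF, −78 °C → rt
Reagents that add atoms: bromochloromethane, ClCBr
Why: Matteson homologation with (chloromethyl)lithium made in situ: the carbenoid adds to boron at −78 °C and on warming the aryl group migrates from boron to carbon with loss of chloride, inserting the benzylic CH2 (C4).

Step 6
Reactants: 3 2,3-dimethoxybenzene-1,4-diol
Product: 9 1,4-bis(benzyloxy)-2,3-dimethoxybenzene
Conditions: BnBr, K2CO3, DMF (degassed, Ar), 60 °C
Reagents that add atoms: benzyl bromide, BrCc1ccccc1
Why: Williamson benzylation of both phenols of the second portion of 3; benzyl ethers are chosen for ring B because they survive every later step and fall in the last one.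

Step 7
Reactants: 9 1,4-bis(benzyloxy)-2,3-dimethoxybenzene
Product: 10 1,4-bis(benzyloxy)-5-bromo-2,3-dimethoxybenzene
Conditions: NBS, MeCN, 0 °C → rt (dark)
Reagents that add atoms: N-bromosuccinimide, O=C1CCC(=O)N1Br
Why: Electrophilic aromatic bromination of a tetraalkoxybenzene; the two free positions are equivalent and the first bromine deactivates the ring enough to stop at the monobromide.

Step 8
Reactants: 10 1,4-bis(benzyloxy)-5-bromo-2,3-dimethoxybenzene
Product: 11 [2,5-bis(benzyloxy)-3,4-dimethoxyphenyl]magnesium bromide
Conditions: Mg turnings, I2 (cat.), THF, 50 °C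
Reagents that add atoms: magnesium, [Mg]
Why: Direct magnesium insertion into an aryl bromide; the ortho benzyloxy group stabilises the Grignard reagent by chelation and benzyl ethers are inert to it.

Step 9
Reactants: 8 (4S,5S)-4,5-dicyclohexyl-2-{[3,4-dimethoxy-2,5-bis(methoxymethoxy)phenyl]methyl}-1,3,2-dioxaborolane; 11 [2,5-bis(benzyloxy)-3,4-dimethoxyphenyl]magnesium bromide; 12 dichloromethane
Product: 14 (4S,5S)-2-{(1S)-1-[2,5-bis(benzyloxy)-3,4-dimethoxyphenyl]-2-[3,4-dimethoxy-2,5-bis(methoxymethoxy)phenyl]ethyl}-4,5-dicyclohexyl-1,3,2-dioxaborolane, via α-chloro boronic ester 13 (not isolated)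
Conditions: 12, n-BuLi, THF, −100 °C; 8; ZnCl2, −100 °C → rt; hexane, filtration of salts (Ar); then 11, THF, −78 °C → rt
Reagents that add atoms: none
Why: Matteson asymmetric homologation followed by Grignard substitution of the α-chloro boronic ester, both known for benzylboronic esters of C2-symmetric diols and for aryl Grignard reagents. (Dichloromethyl)lithium, made from 12 at −100 °C, adds to boron of 8 to give a tetracoordinate ate complex. On warming with ZnCl2 the ring A benzyl group shifts from boron to carbon anti to one departing chloride and forms C3–C4; the two chlorides are diastereotopic, and the (S,S)-diol, with ZnCl2 bridging a ring oxygen and the leaving chloride, selects the one whose loss gives (1R)-13. After the salts are removed, 11 adds to boron of 13 and the ring B aryl group migrates with inversion at carbon as the second chloride leaves, forming C3–C1′ and (1S)-14. No ring is closed. C3 is therefore controlled by the diol in the first migration and by the stereospecific inversion in the second. The step needs carbon rather than oxygen to migrate and 13 not to epimerise by chloride exchange; ZnCl2 binds free chloride, the salts are filtered off before 11 is added, and the MOM and benzyl ethers are inert to both organometallics at these temperatures.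

Step 10
Reactants: 14 (4S,5S)-2-{(1S)-1-[2,5-bis(benzyloxy)-3,4-dimethoxyphenyl]-2-[3,4-dimethoxy-2,5-bis(methoxymethoxy)phenyl]ethyl}-4,5-dicyclohexyl-1,3,2-dioxaborolane
Product: 16 (2S)-2-[2,5-bis(benzyloxy)-3,4-dimethoxyphenyl]-3-[3,4-dimethoxy-2,5-bis(methoxymethoxy)phenyl]propan-1-ol, via homologated boronic ester 15 (not isolated)
Conditions: BrCH2Cl, n-BuLi, THF, −78 °C → rt; then NaOH, H2O2, THF/H2O, 0 °C → rt
Reagents that add atoms: bromochloromethane, ClCBr; hydrogen peroxide, OO
Why: A second Matteson homologation with (chloromethyl)lithium: the secondary benzylic carbon migrates from boron to the carbenoid carbon with retention, so C3 is untouched, and alkaline H2O2 oxidises the new primary C–B bond to the alcohol and releases diol 5 for recovery.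

Step 11
Reactants: 16 (2S)-2-[2,5-bis(benzyloxy)-3,4-dimethoxyphenyl]-3-[3,4-dimethoxy-2,5-bis(methoxymethoxy)phenyl]propan-1-ol
Product: 17 (2S)-2-[2,5-bis(benzyloxy)-3,4-dimethoxyphenyl]-3-[3,4-dimethoxy-2,5-bis(methoxymethoxy)phenyl]propyl methanesulfonate
Conditions: MsCl, Et3N, CH2Cl2, 0 °C
Reagents that add atoms: methanesulfonyl chloride, CS(=O)(=O)Cl
Why: Sulfonylation of a primary alcohol; it makes C2 an electrophile while every phenol is still masked.

Step 12
Reactants: 17 (2S)-2-[2,5-bis(benzyloxy)-3,4-dimethoxyphenyl]-3-[3,4-dimethoxy-2,5-bis(methoxymethoxy)phenyl]propyl methanesulfonate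
Product: 19 (3S)-3-[2,5-bis(benzyloxy)-3,4-dimethoxyphenyl]-7,8-dimethoxy-3,4-dihydro-2H-1-benzopyran-6-ol, via hydroquinone mesylate 18 (not isolated)
Conditions: HCl (cat.), MeOH, 40 °C; evaporation; then K2CO3, DMF (degassed, Ar), rt
Reagents that add atoms: none
Why: Acetal methanolysis removes both aryl MOM ethers without touching the benzyl ethers or the mesylate, and the ortho phenoxide of 18 then closes ring C by intramolecular Williamson etherification (6-exo-tet); the para phenol cannot reach C2 and the ring B oxygens are still benzylated, so only the chroman can form.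

Step 13
Reactants: 19 (3S)-3-[2,5-bis(benzyloxy)-3,4-dimethoxyphenyl]-7,8-dimethoxy-3,4-dihydro-2H-1-benzopyran-6-ol
Product: 21 5-[(3S)-6-hydroxy-7,8-dimethoxy-3,4-dihydro-2H-1-benzopyran-3-yl]-2,3-dimethoxycyclohexa-2,5-diene-1,4-dione, via hydroquinone 20 (not isolated)
Conditions: H2 (1 atm), 10% Pd/C, EtOAc, rt; filtration; then Ag2O, MgSO4, Et2O, 0 °C
Reagents that add atoms: none
Why: Hydrogenolysis cleaves the two aryl benzyl ethers and leaves the chroman untouched, since neither of its C–O bonds is a benzylic C–O bond; Ag2O is a neutral heterogeneous oxidant that should take the very electron-rich hydroquinone 20 to the quinone much faster than it attacks the monohydric ring A phenol, and no base is present to shift the C3 hydrogen.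

## Compound list

1 | 2,3-dimethoxyphenol | COc1cccc(O)c1OC | starting material
2 | 2,3-dimethoxy-1,4-benzoquinone | COC1=C(OC)C(=O)C=CC1=O | intermediate
3 | 2,3-dimethoxybenzene-1,4-diol | COc1c(O)ccc(O)c1OC | intermediate
4 | 2,3-dimethoxy-1,4-bis(methoxymethoxy)benzene | COCOc1ccc(OCOC)c(OC)c1OC | intermediate
5 | (1S,2S)-1,2-dicyclohexylethane-1,2-diol | C1CCCCC1[C@H](O)[C@H](C1CCCCC1)O | starting material
6 | [3,4-dimethoxy-2,5-bis(methoxymethoxy)phenyl]boronic acid | OB(O)c1cc(OCOC)c(OC)c(OC)c1OCOC | intermediate
7 | (4S,5S)-4,5-dicyclohexyl-2-[3,4-dimethoxy-2,5-bis(methoxymethoxy)phenyl]-1,3,2-dioxaborolane | COCOc1cc(B2O[C@@H](C3CCCCC3)[C@H](C3CCCCC3)O2)c(OCOC)c(OC)c1OC | intermediate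
8 | (4S,5S)-4,5-dicyclohexyl-2-{[3,4-dimethoxy-2,5-bis(methoxymethoxy)phenyl]methyl}-1,3,2-dioxaborolane | COCOc1cc(CB2O[C@@H](C3CCCCC3)[C@H](C3CCCCC3)O2)c(OCOC)c(OC)c1OC | intermediate
9 | 1,4-bis(benzyloxy)-2,3-dimethoxybenzene | COc1c(OC)c(OCc2ccccc2)ccc1OCc1ccccc1 | intermediate
10 | 1,4-bis(benzyloxy)-5-bromo-2,3-dimethoxybenzene | COc1c(OC)c(OCc2ccccc2)c(Br)cc1OCc1ccccc1 | intermediate
11 | [2,5-bis(benzyloxy)-3,4-dimethoxyphenyl]magnesium bromide | Br[Mg]c1cc(OCc2ccccc2)c(OC)c(OC)c1OCc1ccccc1 | intermediate
12 | dichloromethane | ClCCl | starting material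
13 | (4S,5S)-2-{(1R)-1-chloro-2-[3,4-dimethoxy-2,5-bis(methoxymethoxy)phenyl]ethyl}-4,5-dicyclohexyl-1,3,2-dioxaborolane | COCOc1cc(C[C@H](Cl)B2O[C@@H](C3CCCCC3)[C@H](C3CCCCC3)O2)c(OCOC)c(OC)c1OC | intermediate
14 | (4S,5S)-2-{(1S)-1-[2,5-bis(benzyloxy)-3,4-dimethoxyphenyl]-2-[3,4-dimethoxy-2,5-bis(methoxymethoxy)phenyl]ethyl}-4,5-dicyclohexyl-1,3,2-dioxaborolane | COCOc1cc(C[C@H](B2O[C@@H](C3CCCCC3)[C@H](C3CCCCC3)O2)c2cc(OCc3ccccc3)c(OC)c(OC)c2OCc2ccccc2)c(OCOC)c(OC)c1OC | intermediate
15 | (4S,5S)-2-{(2S)-2-[2,5-bis(benzyloxy)-3,4-dimethoxyphenyl]-3-[3,4-dimethoxy-2,5-bis(methoxymethoxy)phenyl]propyl}-4,5-dicyclohexyl-1,3,2-dioxaborolane | COCOc1cc(C[C@H](CB2O[C@@H](C3CCCCC3)[C@H](C3CCCCC3)O2)c2cc(OCc3ccccc3)c(OC)c(OC)c2OCc2ccccc2)c(OCOC)c(OC)c1OC | intermediate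
16 | (2S)-2-[2,5-bis(benzyloxy)-3,4-dimethoxyphenyl]-3-[3,4-dimethoxy-2,5-bis(methoxymethoxy)phenyl]propan-1-ol | COCOc1cc(C[C@H](CO)c2cc(OCc3ccccc3)c(OC)c(OC)c2OCc2ccccc2)c(OCOC)c(OC)c1OC | intermediate
17 | (2S)-2-[2,5-bis(benzyloxy)-3,4-dimethoxyphenyl]-3-[3,4-dimethoxy-2,5-bis(methoxymethoxy)phenyl]propyl methanesulfonate | COCOc1cc(C[C@H](COS(C)(=O)=O)c2cc(OCc3ccccc3)c(OC)c(OC)c2OCc2ccccc2)c(OCOC)c(OC)c1OC | intermediate
18 | (2S)-2-[2,5-bis(benzyloxy)-3,4-dimethoxyphenyl]-3-(2,5-dihydroxy-3,4-dimethoxyphenyl)propyl methanesulfonate | Oc1cc(C[C@H](COS(C)(=O)=O)c2cc(OCc3ccccc3)c(OC)c(OC)c2OCc2ccccc2)c(O)c(OC)c1OC | intermediate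
19 | (3S)-3-[2,5-bis(benzyloxy)-3,4-dimethoxyphenyl]-7,8-dimethoxy-3,4-dihydro-2H-1-benzopyran-6-ol | COc1c(OC)c(OCc2ccccc2)cc([C@H]2COc3c(cc(O)c(OC)c3OC)C2)c1OCc1ccccc1 | intermediate
20 | 2-[(3S)-6-hydroxy-7,8-dimethoxy-3,4-dihydro-2H-1-benzopyran-3-yl]-5,6-dimethoxybenzene-1,4-diol | COc1c(OC)c(O)cc([C@H]2COc3c(cc(O)c(OC)c3OC)C2)c1O | intermediate
21 | 5-[(3S)-6-hydroxy-7,8-dimethoxy-3,4-dihydro-2H-1-benzopyran-3-yl]-2,3-dimethoxycyclohexa-2,5-diene-1,4-dione | COC1=C(OC)C(=O)C([C@H]2COc3c(cc(O)c(OC)c3OC)C2)=CC1=O | target

## Step count and least certain steps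

Total: 13 steps. Longest linear sequence: 10 steps from 1 (steps 1, 2, 3, 4, 5, 9, 10, 11, 12, 13; the ring B branch through steps 1, 2, 6, 7, 8 joins at step 9 and is equally long).

**Step 9 (key step).** The most likely failure is loss of stereochemical purity by chloride-promoted epimerisation of 13 while the second ate complex forms slowly. Grignard 11 carries an ortho benzyloxy group, and the boron of 13 is shielded by the cyclohexyl groups of the diol. The same delay gives the ate complex time to undergo oxygen instead of carbon migration. Fallback, from 10 and 4 and back to the route at 16: the stereocenter is set by an Evans alkylation instead. Bromide 10 is coupled with the Reformatsky reagent BrZnCH2CO2Et (Pd(dba)2, XPhos) to ethyl [2,5-bis(benzyloxy)-3,4-dimethoxyphenyl]acetate F1. F1 is saponified (LiOH) to [2,5-bis(benzyloxy)-3,4-dimethoxyphenyl]acetic acid F2, which is condensed (DCC, DMAP) with (S)-4-benzyl-1,3-oxazolidin-2-one to the N-arylacetyl oxazolidinone F3. Ring A is supplied as an electrophile: lithiated 4 (n-BuLi, then DMF) gives 3,4-dimethoxy-2,5-bis(methoxymethoxy)benzaldehyde F4, NaBH4 gives the benzyl alcohol F5, and CBr4/PPh3 gives the benzyl bromide F6. The sodium enolate of F3 (NaN(SiMe3)2, THF, −78 °C) is alkylated by F6 on the face away from the auxiliary benzyl group to give the (2S)-alkylated imide F7, and LiBH4 then releases 16.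

**Step 10.** Addition of the carbenoid to the hindered secondary boronic ester may be slower than its decomposition, giving incomplete conversion. The primary boronic ester product can also take up a second CH2 unit if carbenoid is still present when migration starts. Fallback, from 14 and back at 16: a Zweifel olefination (vinylmagnesium bromide; I2; NaOMe) replaces boron by a vinyl group with retention to give the terminal alkene F8. Oxidative cleavage (OsO4 cat., NaIO4, 2,6-lutidine) gives the aldehyde F9, which is reduced at once with NaBH4 to 16 before its α-hydrogen can exchange.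

**Step 12.** Under base the freed ring A hydroquinone may be oxidised by traces of oxygen to the quinone, which can no longer cyclise. In the acidic stage chloride or methanol may displace the mesylate. Fallback, from 16 and back at 19: the MOM ethers of 16 are removed first (HCl, MeOH) to give the hydroquinone alcohol F10. F10 is then cyclised by redox-neutral dehydration with (cyanomethylene)tributylphosphorane in toluene at 80 °C, a Mitsunobu-type closure that uses neither base nor azodicarboxylate, to give 19.

**Step 5.** Double insertion of the carbenoid, or direct addition of n-BuLi to boron, would give mixtures of homologues. Fallback, from 4 and back at 8: the same ate complex is approached from the opposite pair of partners with exact stoichiometry. Triisopropyl borate, BrCH2Cl and n-BuLi give diisopropyl (chloromethyl)boronate F11, which is transesterified with diol 5 to the (S,S)-diol (chloromethyl)boronate F12. Lithiated 4 (n-BuLi, TMEDA) adds to F12 at −78 °C, and on warming the aryl group displaces chloride to give 8.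

**Step 13.** The oxidant may also attack the free ring A phenol (oxidative coupling), or prolonged contact may shift the C3 hydrogen. Fallback, from 19 and back at 21: the phenol is masked during the oxidation. Silylation of 19 (TBSCl, imidazole) gives the silyl ether F13. Hydrogenolysis gives the silylated hydroquinone F14, which Ag2O oxidises to the silylated quinone F15. Buffered HF·pyridine in THF at 0 °C then frees 21.

## Further compounds

F1 | step 9 | ethyl [2,5-bis(benzyloxy)-3,4-dimethoxyphenyl]acetate | CCOC(=O)Cc1cc(OCc2ccccc2)c(OC)c(OC)c1OCc1ccccc1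
F2 | step 9 | [2,5-bis(benzyloxy)-3,4-dimethoxyphenyl]acetic acid | OC(=O)Cc1cc(OCc2ccccc2)c(OC)c(OC)c1OCc1ccccc1
F3 | step 9 | (4S)-4-benzyl-3-{[2,5-bis(benzyloxy)-3,4-dimethoxyphenyl]acetyl}-1,3-oxazolidin-2-one | O=C(Cc1cc(OCc2ccccc2)c(OC)c(OC)c1OCc1ccccc1)N1[C@@H](Cc2ccccc2)COC1=O
F4 | step 9 | 3,4-dimethoxy-2,5-bis(methoxymethoxy)benzaldehyde | COCOc1cc(C=O)c(OCOC)c(OC)c1OC
F5 | step 9 | [3,4-dimethoxy-2,5-bis(methoxymethoxy)phenyl]methanol | COCOc1cc(CO)c(OCOC)c(OC)c1OC
F6 | step 9 | 1-(bromomethyl)-3,4-dimethoxy-2,5-bis(methoxymethoxy)benzene | COCOc1cc(CBr)c(OCOC)c(OC)c1OC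
F7 | step 9 | (4S)-4-benzyl-3-{(2S)-2-[2,5-bis(benzyloxy)-3,4-dimethoxyphenyl]-3-[3,4-dimethoxy-2,5-bis(methoxymethoxy)phenyl]propanoyl}-1,3-oxazolidin-2-one | COCOc1cc(C[C@H](C(=O)N2[C@@H](Cc3ccccc3)COC2=O)c2cc(OCc3ccccc3)c(OC)c(OC)c2OCc2ccccc2)c(OCOC)c(OC)c1OC
F8 | step 10 | 1,4-bis(benzyloxy)-5-{(2R)-1-[3,4-dimethoxy-2,5-bis(methoxymethoxy)phenyl]but-3-en-2-yl}-2,3-dimethoxybenzene | COCOc1cc(C[C@H](C=C)c2cc(OCc3ccccc3)c(OC)c(OC)c2OCc2ccccc2)c(OCOC)c(OC)c1OC
F9 | step 10 | (2S)-2-[2,5-bis(benzyloxy)-3,4-dimethoxyphenyl]-3-[3,4-dimethoxy-2,5-bis(methoxymethoxy)phenyl]propanal | COCOc1cc(C[C@H](C=O)c2cc(OCc3ccccc3)c(OC)c(OC)c2OCc2ccccc2)c(OCOC)c(OC)c1OC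
F10 | step 12 | 2-{(2S)-2-[2,5-bis(benzyloxy)-3,4-dimethoxyphenyl]-3-hydroxypropyl}-5,6-dimethoxybenzene-1,4-diol | Oc1cc(C[C@H](CO)c2cc(OCc3ccccc3)c(OC)c(OC)c2OCc2ccccc2)c(O)c(OC)c1OC
F11 | step 5 | dipropan-2-yl (chloromethyl)boronate | ClCB(OC(C)C)OC(C)C
F12 | step 5 | (4S,5S)-2-(chloromethyl)-4,5-dicyclohexyl-1,3,2-dioxaborolane | ClCB1O[C@@H](C2CCCCC2)[C@H](C2CCCCC2)O1
F13 | step 13 | tert-butyl{[(3S)-3-[2,5-bis(benzyloxy)-3,4-dimethoxyphenyl]-7,8-dimethoxy-3,4-dihydro-2H-1-benzopyran-6-yl]oxy}dimethylsilane | COc1c(OC)c(OCc2ccccc2)cc([C@H]2COc3c(cc(O[Si](C)(C)C(C)(C)C)c(OC)c3OC)C2)c1OCc1ccccc1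
F14 | step 13 | 2-[(3S)-6-{[tert-butyl(dimethyl)silyl]oxy}-7,8-dimethoxy-3,4-dihydro-2H-1-benzopyran-3-yl]-5,6-dimethoxybenzene-1,4-diol | COc1c(OC)c(O)cc([C@H]2COc3c(cc(O[Si](C)(C)C(C)(C)C)c(OC)c3OC)C2)c1O
F15 | step 13 | 5-[(3S)-6-{[tert-butyl(dimethyl)silyl]oxy}-7,8-dimethoxy-3,4-dihydro-2H-1-benzopyran-3-yl]-2,3-dimethoxycyclohexa-2,5-diene-1,4-dione | COC1=C(OC)C(=O)C([C@H]2COc3c(cc(O[Si](C)(C)C(C)(C)C)c(OC)c3OC)C2)=CC1=O
A1 | alternative 1 | 5-[(3S)-7,8-dimethoxy-6-{[tri(propan-2-yl)silyl]oxy}-3,4-dihydro-2H-1-benzopyran-3-yl]-2,3-dimethoxycyclohexa-2,5-diene-1,4-dione | COC1=C(OC)C(=O)C([C@H]2COc3c(cc(O[Si](C(C)C)(C(C)C)C(C)C)c(OC)c3OC)C2)=CC1=O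
A2 | alternative 1 | 4-({(3S)-7,8-dimethoxy-6-{[tri(propan-2-yl)silyl]oxy}-3,4-dihydro-2H-1-benzopyran-3-yl}ethynyl)-4-hydroxy-2,3-dimethoxycyclobut-2-en-1-one | COC1=C(OC)C(O)(C#C[C@H]2COc3c(cc(O[Si](C(C)C)(C(C)C)C(C)C)c(OC)c3OC)C2)C1=O
A3 | alternative 1 | {[(3S)-3-ethynyl-7,8-dimethoxy-3,4-dihydro-2H-1-benzopyran-6-yl]oxy}tri(propan-2-yl)silane | C#C[C@H]1COc2c(cc(O[Si](C(C)C)(C(C)C)C(C)C)c(OC)c2OC)C1
A4 | alternative 1 | 3,4-dimethoxycyclobut-3-ene-1,2-dione (dimethyl squarate) | COC1=C(OC)C(=O)C1=O
A5 | alternative 2 | cis-2-(benzyloxy)-3,4,9,10-tetramethoxypterocarpan-8-ol | COc1c(OCc2ccccc2)cc2c(c1OC)OC[C@H]1[C@@H]2Oc2c(OC)c(OC)c(O)cc21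
A6 | alternative 2 | 6-(benzyloxy)-7,8-dimethoxy-2H-chromene | COc1c(OCc2ccccc2)cc2C=CCOc2c1OC
A7 | alternative 3 | 6-(benzyloxy)-3-[2,5-bis(benzyloxy)-3,4-dimethoxyphenyl]-7,8-dimethoxychromenylium chloride | COc1c(OCc2ccccc2)cc2cc(-c3cc(OCc4ccccc4)c(OC)c(OC)c3OCc3ccccc3)c[o+]c2c1OC.[Cl-]
A8 | alternative 3 | 5-(benzyloxy)-6,7-dimethoxy-1-benzofuran | COc1c(OCc2ccccc2)cc2ccoc2c1OC
A9 | alternative 3 | 3-[2,5-bis(benzyloxy)-3,4-dimethoxyphenyl]-3-chloro-3H-diazirine | COc1c(OC)c(OCc2ccccc2)cc(C2(Cl)N=N2)c1OCc1ccccc1
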